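**Plan**

- Numbering and enabling feature: abietane C1–C20 for the diterpene part, thujane C1'–C10' for the C10 unit (C10' = carbinol carbon on C7, C4' = spiro carbon on C14, C1' = i-Pr-bearing bridgehead, C5'/C6' = cyclopropane CH/CH2). Unravelled, the cyclopentane C1'–C5' fused to the cyclopropane C1'/C5'/C6' is a 3,3-disubstituted hex-1-en-5-yne centred on C4': a vinyl group (C5'=C6') and a 4-methylpent-2-ynyl arm (C3'–C2'≡C1'–i-Pr).
- Retrosynthetic cuts, in order: quinone methide to catechol (ring C aromatic, C7–H); C2'–C3' (H2); C1'–C5' and C1'–C6' (enyne cycloisomerisation); C5'=C6' (methylenation); C14–C4' (epoxide–arene Friedel–Crafts); C7–C10' (aldol with an epoxy aldehyde); C6=O (epoxide rearrangement of the 6,7-alkene); C9–C10 and C4–C5 (polyene cyclisation); C6–C7 chain bond (benzyl Grignard plus geranyl chloride).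
- Forward ring order: ring C is bought as an arene; rings A and B arise together by polyene cyclisation; the five-membered ring C7–C8–C14–C4'–C10' closes by intramolecular arylation; last, in one gold-catalysed event, the thujane cyclopentane closes together with its cyclopropane.
- Stereochemistry: C10 from a chiral-acid-controlled cyclisation; C5 (β-H, cis) by equilibration of the 6-ketone; C4' from a Sharpless epoxidation, relayed with inversion; C10' from a Cornforth-controlled aldol on the epoxy aldehyde; C1'/C5' from the 10'α-silyloxy group in the key step.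

Key step: step 19

**Remarks**

- α/β are the faces of the usual abietane drawing (C20 methyl β); for the flat ring C7–C8–C14–C4'–C10' they mean the same two faces.
- Assumption: in abieta-8,11,13-trien-6-ones the cis-fused (5β-H) ketone is taken to be the thermodynamic C5 epimer.
- Assumption: the (R)-binaphthol-derived acid is taken to give the 10S series; if it does not, its enantiomer is used.
- C7 of compounds 21–29 is drawn 7α-H (anti aldol); this centre is temporary and is erased in step 21.

**Route**

Step 1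
Reactants: 1 3-bromo-4,5-dihydroxybenzaldehyde
Product: 2 3,4-bis(benzyloxy)-5-bromobenzaldehyde
Conditions: BnBr (2.2 equiv), K2CO3, DMF, 60 °C
Reagents that add atoms: benzyl bromide, BrCc1ccccc1
Why: Double Williamson O-benzylation of the catechol; benzyl ethers should tolerate the Lewis acids, bases and oxidants used later and leave by neutral hydrogenolysis at the end.

Step 2
Reactants: 2 3,4-bis(benzyloxy)-5-bromobenzaldehyde
Product: 3 3,4-bis(benzyloxy)-5-(propan-2-yl)benzaldehyde
Conditions: i-PrZnBr, Pd(OAc)2 (1 mol %), CPhos (2 mol %), THF/toluene, 25 °C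
Reagents that add atoms: isopropylzinc bromide, CC(C)[Zn]Br
Why: Negishi coupling of a secondary alkylzinc halide with the aryl bromide, the biaryl dialkylphosphine favouring reductive elimination over β-hydride isomerisation to n-propyl, while the organozinc tolerates the aldehyde.

Step 3
Reactants: 3 3,4-bis(benzyloxy)-5-(propan-2-yl)benzaldehyde
Product: 4 [3,4-bis(benzyloxy)-5-(propan-2-yl)phenyl]methanol
Conditions: NaBH4, MeOH/THF, 0 °C
Reagents that add atoms: none
Why: Borohydride reduction of the aryl aldehyde to the benzylic alcohol.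

Step 4
Reactants: 4 [3,4-bis(benzyloxy)-5-(propan-2-yl)phenyl]methanol
Product: 5 1,2-bis(benzyloxy)-5-(chloromethyl)-3-(propan-2-yl)benzene
Conditions: SOCl2, CH2Cl2, 0 → 25 °C
Reagents that add atoms: thionyl chloride, ClS(Cl)=O
Why: Chlorodehydroxylation of the benzylic alcohol through its chlorosulfite.

Step 5
Reactants: 5 1,2-bis(benzyloxy)-5-(chloromethyl)-3-(propan-2-yl)benzene; 6 geranyl chloride [(2E)-1-chloro-3,7-dimethylocta-2,6-diene]
Product: 8 1,2-bis(benzyloxy)-5-[(3E)-4,8-dimethylnona-3,7-dien-1-yl]-3-(propan-2-yl)benzene, via benzylic Grignard reagent 7 (not isolated)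
Conditions: Mg turnings, THF, 0 °C (slow addition of 5); then 6, THF, 0 → 25 °C
Reagents that add atoms: none
Why: Grignard formation and SN2 coupling with the primary allylic chloride should keep the E alkene and give the homogeranyl arene needed for polyene cyclisation.

Step 6
Reactants: 8 1,2-bis(benzyloxy)-5-[(3E)-4,8-dimethylnona-3,7-dien-1-yl]-3-(propan-2-yl)benzene
Product: 9 (5S,10S)-11,12-bis(benzyloxy)abieta-8,11,13-triene (trans-fused, 5α-H, 10β-CH3)
Conditions: (R)-3,3'-dichloro-BINOL·SbCl5 complex (0.5 equiv), CH2Cl2, −78 °C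
Reagents that add atoms: none
Why: Enantioselective proton-initiated cationic polyene cyclisation (chiral Brønsted acid activated by a Lewis acid): face-selective protonation of the terminal alkene, chair–chair folding and Friedel–Crafts termination at the less hindered ortho carbon C9 (para to i-Pr) should give the trans-fused tricycle with C10 set by the catalyst.

Step 7
Reactants: 9 (5S,10S)-11,12-bis(benzyloxy)abieta-8,11,13-triene
Product: 10 (5S,10S)-11,12-bis(benzyloxy)abieta-6,8,11,13-tetraene
Conditions: DDQ (1.1 equiv), toluene, 80 °C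
Reagents that add atoms: none
Why: DDQ dehydrogenation by hydride abstraction from benzylic C7 (assisted by the para oxygen on C12) and loss of H-6 gives the styrenic 6,7-alkene.

Step 8
Reactants: 10 (5S,10S)-11,12-bis(benzyloxy)abieta-6,8,11,13-tetraene
Product: 12 (5S,10S)-11,12-bis(benzyloxy)abieta-8,11,13-trien-6-one (trans-fused), via 6α,7α-epoxide 11 (not isolated)
Conditions: m-CPBA, NaHCO3, CH2Cl2, 0 °C; then BF3·OEt2 (0.2 equiv), CH2Cl2, −78 → 0 °C
Reagents that add atoms: m-chloroperoxybenzoic acid, OOC(=O)c1cccc(Cl)c1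
Why: Prilezhaev epoxidation on the α face (anti to the axial C20 methyl) followed by Meinwald rearrangement, in which benzylic C7–O ionisation and a 1,2-hydride shift from C6 put the carbonyl on C6 without touching C5.

Step 9
Reactants: 12 (5S,10S)-11,12-bis(benzyloxy)abieta-8,11,13-trien-6-one
Product: 13 (5R,10S)-11,12-bis(benzyloxy)abieta-8,11,13-trien-6-one (cis-fused, 5β-H)
Conditions: NaOMe (0.5 equiv), degassed MeOH/THF, 25 °C, Ar
Reagents that add atoms: none
Why: Reversible enolisation towards C5 should equilibrate the ring fusion to the cis 6-ketone, which relieves the C19/C20 syn-diaxial and C18/C6=O peri interactions of the trans isomer, so C5 is set thermodynamically.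

Step 10
Reactants: 14 3-methylbut-1-yne; 15 ethyl 2-(bromomethyl)prop-2-enoate
Product: 16 ethyl 6-methyl-2-methylidenehept-4-ynoate
Conditions: CuI (10 mol %), K2CO3, DMF, 25 °C
Reagents that add atoms: none
Why: Copper-acetylide allylic substitution (SN2 and SN2' give the same product with this allyl unit) builds the skipped enyne.

Step 11
Reactants: 16 ethyl 6-methyl-2-methylidenehept-4-ynoate
Product: 17 6-methyl-2-methylidenehept-4-yn-1-ol
Conditions: i-Bu2AlH (2.2 equiv), CH2Cl2, −78 °C; Rochelle salt work-up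
Reagents that add atoms: none
Why: 1,2-Reduction of the acrylate ester by the aluminium hydride gives the 2-substituted allylic alcohol and leaves alkyne and alkene alone.

Step 12
Reactants: 17 6-methyl-2-methylidenehept-4-yn-1-ol
Product: 18 [(2R)-2-(4-methylpent-2-yn-1-yl)oxiran-2-yl]methanol
Conditions: Ti(OiPr)4 (10 mol %), D-(−)-diethyl tartrate (12 mol %), t-BuOOH, 4 Å sieves, CH2Cl2, −20 °C
Reagents that add atoms: tert-butyl hydroperoxide, CC(C)(C)OO
Why: Sharpless asymmetric epoxidation of the 2-substituted allylic alcohol; the D-(−)-tartrate titanium complex delivers oxygen to the face that gives the (R)-epoxy alcohol, fixing the carbon that becomes C4'.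

Step 13
Reactants: 18 [(2R)-2-(4-methylpent-2-yn-1-yl)oxiran-2-yl]methanol
Product: 19 (2S)-2-(4-methylpent-2-yn-1-yl)oxirane-2-carbaldehyde
Conditions: Dess–Martin periodinane, NaHCO3, CH2Cl2, 0 → 25 °C
Reagents that add atoms: none
Why: Dess–Martin oxidation gives the α-quaternary epoxy aldehyde, which cannot enolise and so keeps its configuration.

Step 14
Reactants: 13 (5R,10S)-11,12-bis(benzyloxy)abieta-8,11,13-trien-6-one; 19 (2S)-2-(4-methylpent-2-yn-1-yl)oxirane-2-carbaldehyde
Product: 21 (5R,10S)-11,12-bis(benzyloxy)-7-{(R)-hydroxy[(2S)-2-(4-methylpent-2-yn-1-yl)oxiran-2-yl]methyl}abieta-8,11,13-trien-6-one (7α-H), via lithium enolate 20 (not isolated)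
Conditions: LiN(i-Pr)2 (1.05 equiv), THF, −78 °C; then 19; AcOH quench at −78 °C
Reagents that add atoms: none
Why: Kinetic deprotonation at benzylic C7 and aldol addition through a closed Zimmerman–Traxler transition state; the aldehyde should react in the Cornforth conformer (C=O anti to the oxirane C–O) on the face away from the oxirane CH2, which sets C10', while the anti-aldol centre C7 is temporary.

Step 15
Reactants: 21 aldol adduct
Product: 22 tert-butyldimethylsilyl ether of 21 at O-10'
Conditions: TBSOTf (1.2 equiv), 2,6-lutidine, CH2Cl2, −78 °C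
Reagents that add atoms: tert-butyldimethylsilyl triflate, CC(C)(C)[Si](C)(C)OS(=O)(=O)C(F)(F)F
Why: Silylation of the hindered secondary alcohol with the silyl triflate blocks retro-aldol and installs the steric control element on the α face.

Step 16
Reactants: 22 silyl ether
Product: 23 (5R,10S)-11,12-bis(benzyloxy)-6-oxoabieta-8,11,13-triene bridged from C7 to C14 by C10'(α-OTBS)–C4'[α-CH2OH, β-(4-methylpent-2-yn-1-yl)] (7α-H)
Conditions: (CF3)2CHOH, 0 → 25 °C
Reagents that add atoms: none
Why: Intramolecular Friedel–Crafts alkylation (epoxy–arene cyclisation) under hydrogen-bond activation: C14, the only free arene position and para to O-11, should open the oxirane at its tertiary carbon in a 5-exo mode with inversion, turning the Sharpless-derived centre into quaternary C4' with the CH2OH arm cis to the silyloxy group.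

Step 17
Reactants: 23 primary alcohol
Product: 24 the corresponding C4'α-carbaldehyde
Conditions: Dess–Martin periodinane, NaHCO3, CH2Cl2, 25 °C
Reagents that add atoms: none
Why: Dess–Martin oxidation of the neopentyl primary alcohol, leaving ketone, silyl ether and alkyne untouched.

Step 18
Reactants: 24 aldehyde
Product: 25 the corresponding C4'α-vinyl compound (3-vinyl-3-propargyl 1,5-enyne)
Conditions: CH2I2, Zn, Ti(OiPr)4, THF, 25 °C
Reagents that add atoms: diiodomethane, ICI
Why: Takai-type methylenation with the gem-dizinc/titanium reagent is non-basic (no β-elimination of the silyloxy ketone) and selective for the aldehyde over the ketone, and completes the 1,5-enyne.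

Step 19
Reactants: 25 1,5-enyne
Product: 26 the spiro bicyclo[3.1.0]hex-2-ene (C2'=C3' alkene, C1' i-Pr, cyclopropane CH2 C6' syn to C14, C5' on the α face)
Conditions: Ph3PAuCl (5 mol %), AgSbF6 (5 mol %), CH2Cl2, 25 °C
Reagents that add atoms: none
Why: Cationic Ph3PAu+ binds the C2'≡C1' alkyne and the C5'=C6' vinyl group attacks C1' with both of its carbons, giving a cyclopropyl gold carbene at C2' that collapses by a 1,2-hydride shift from C3' and loss of the metal to leave the C2'=C3' alkene. The closest known reaction type is the gold- or platinum-catalysed cycloisomerisation of 1,5-enynes to bicyclo[3.1.0]hex-2-enes, applied here to a 3,3-disubstituted hex-1-en-5-yne with an internal alkyne. The cyclopentene C4'–C3'–C2'–C1'–C5' closes in the 5-endo-dig mode (C5' to C1') and the cyclopropane C1'/C5'/C6' by the accompanying 3-exo attack of C6' on the same alkyne carbon, so the two bridgeheads form together and must be cis. C1' (quaternary) and C5' are set relative to C4' by the vinyl face that reacts: the vinyl group is cis to the bulky 10'α-silyloxy group, so only the rotamer that turns C6' away from that ether and towards C14 is unhindered, which places the cyclopropane methylene syn to C14 as in the target. Chemoselectivity against arene or carbonyl participation is needed and should be secured because the arene is hexasubstituted, the ketone is not a 1,3-dicarbonyl, and the hydride shift can only come from the C3' methylene since C4' is quaternary.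

Step 20
Reactants: 26 bicyclo[3.1.0]hex-2-ene
Product: 27 the saturated spiro thujane (C2'–C3' single bond)
Conditions: KO2CN=NCO2K, AcOH, MeOH/CH2Cl2, 0 → 25 °C
Reagents that add atoms: none
Why: Diimide generated in situ transfers H2 suprafacially to the strained cis-disubstituted alkene and, unlike heterogeneous hydrogenation, should not open the vinylcyclopropane or touch ketone and benzyl ethers.

Step 21
Reactants: 27 saturated bis(benzyl ether)
Product: 30 O-10' silyl ether of the target quinone methide, via catechol 28 (not isolated), via ortho-quinone 29 (not isolated)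
Conditions: H2 (1 atm), Pd(OH)2/C, EtOAc, 25 °C; filter under Ar; then Ag2O, Et2O, 25 °C
Reagents that add atoms: none
Why: Hydrogenolysis of both benzyl ethers gives the catechol, Ag2O dehydrogenates it to the ortho-quinone, and enolisation of the doubly activated H-7 towards O-11 gives the extended para-quinone methide conjugated with the 6-ketone, erasing the temporary C7 centre.

Step 22
Reactants: 30 silyl ether
Product: 31 target, (5R,10S,1'R,4'S,5'S,10'S)-configured C30 quinone methide
Conditions: HF·pyridine, THF, 0 → 25 °C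
Reagents that add atoms: none
Why: Fluoride-mediated cleavage of the secondary silyl ether under mildly acidic conditions should free the C10' alcohol without epimerising C5 or adding a nucleophile to the quinone methide.

**Compound list**

1 | 3-bromo-4,5-dihydroxybenzaldehyde | O=Cc1cc(O)c(O)c(Br)c1 | starting material
2 | 3,4-bis(benzyloxy)-5-bromobenzaldehyde | O=Cc1cc(OCc2ccccc2)c(OCc2ccccc2)c(Br)c1 | intermediate
3 | 3,4-bis(benzyloxy)-5-(propan-2-yl)benzaldehyde | O=Cc1cc(OCc2ccccc2)c(OCc2ccccc2)c(C(C)C)c1 | intermediate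
4 | [3,4-bis(benzyloxy)-5-(propan-2-yl)phenyl]methanol | OCc1cc(OCc2ccccc2)c(OCc2ccccc2)c(C(C)C)c1 | intermediate
5 | 1,2-bis(benzyloxy)-5-(chloromethyl)-3-(propan-2-yl)benzene | ClCc1cc(OCc2ccccc2)c(OCc2ccccc2)c(C(C)C)c1 | intermediate
6 | geranyl chloride, (2E)-1-chloro-3,7-dimethylocta-2,6-diene | ClC/C=C(\C)CCC=C(C)C | starting material
7 | {[3,4-bis(benzyloxy)-5-(propan-2-yl)phenyl]methyl}magnesium chloride | Cl[Mg]Cc1cc(OCc2ccccc2)c(OCc2ccccc2)c(C(C)C)c1 | intermediate
8 | 1,2-bis(benzyloxy)-5-[(3E)-4,8-dimethylnona-3,7-dien-1-yl]-3-(propan-2-yl)benzene | CC(C)=CCC/C(C)=C/CCc1cc(OCc2ccccc2)c(OCc2ccccc2)c(C(C)C)c1 | intermediate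
9 | (5S,10S)-11,12-bis(benzyloxy)abieta-8,11,13-triene (5α-H, 10β-CH3) | CC(C)c1cc2CC[C@H]3C(C)(C)CCC[C@]3(C)c2c(OCc2ccccc2)c1OCc1ccccc1 | intermediate
10 | (5S,10S)-11,12-bis(benzyloxy)abieta-6,8,11,13-tetraene | CC(C)c1cc2C=C[C@H]3C(C)(C)CCC[C@]3(C)c2c(OCc2ccccc2)c1OCc1ccccc1 | intermediate
11 | 6α,7α-epoxide of 10 | CC(C)c1cc2[C@@H]4O[C@@H]4[C@H]3C(C)(C)CCC[C@]3(C)c2c(OCc2ccccc2)c1OCc1ccccc1 | intermediate
12 | (5S,10S)-11,12-bis(benzyloxy)abieta-8,11,13-trien-6-one (trans-fused, 5α-H) | CC(C)c1cc2CC(=O)[C@H]3C(C)(C)CCC[C@]3(C)c2c(OCc2ccccc2)c1OCc1ccccc1 | intermediate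
13 | (5R,10S)-11,12-bis(benzyloxy)abieta-8,11,13-trien-6-one (cis-fused, 5β-H) | CC(C)c1cc2CC(=O)[C@@H]3C(C)(C)CCC[C@]3(C)c2c(OCc2ccccc2)c1OCc1ccccc1 | intermediate
14 | 3-methylbut-1-yne | C#CC(C)C | starting material
15 | ethyl 2-(bromomethyl)prop-2-enoate | C=C(CBr)C(=O)OCC | starting material
16 | ethyl 6-methyl-2-methylidenehept-4-ynoate | C=C(CC#CC(C)C)C(=O)OCC | intermediate
17 | 6-methyl-2-methylidenehept-4-yn-1-ol | C=C(CC#CC(C)C)CO | intermediate
18 | [(2R)-2-(4-methylpent-2-yn-1-yl)oxiran-2-yl]methanol | OC[C@]1(CC#CC(C)C)CO1 | intermediate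
19 | (2S)-2-(4-methylpent-2-yn-1-yl)oxirane-2-carbaldehyde | O=C[C@]1(CC#CC(C)C)CO1 | intermediate
20 | lithium C6–C7 enolate of 13 | CC(C)c1cc2C=C(O[Li])[C@@H]3C(C)(C)CCC[C@]3(C)c2c(OCc2ccccc2)c1OCc1ccccc1 | intermediate
21 | aldol adduct: 13 carrying at C7 (7α-H) the (R)-hydroxy[(2S)-2-(4-methylpent-2-yn-1-yl)oxiran-2-yl]methyl group | CC(C)c1cc2[C@H](C(=O)[C@@H]3C(C)(C)CCC[C@]3(C)c2c(OCc2ccccc2)c1OCc1ccccc1)[C@@H](O)[C@]1(CC#CC(C)C)CO1 | intermediate
22 | O-10' tert-butyldimethylsilyl ether of 21 | CC(C)c1cc2[C@H](C(=O)[C@@H]3C(C)(C)CCC[C@]3(C)c2c(OCc2ccccc2)c1OCc1ccccc1)[C@@H](O[Si](C)(C)C(C)(C)C)[C@]1(CC#CC(C)C)CO1 | intermediate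
23 | C7/C14-bridged tetracycle: 10'α-OTBS, C4' with α-CH2OH and β-(4-methylpent-2-yn-1-yl), 7α-H, 5β-H, 6-oxo, 11,12-bis(benzyloxy) | CC(C)c1c2c3[C@H](C(=O)[C@@H]4C(C)(C)CCC[C@]4(C)c3c(OCc3ccccc3)c1OCc1ccccc1)[C@@H](O[Si](C)(C)C(C)(C)C)[C@]2(CO)CC#CC(C)C | intermediate
24 | C4'α-carbaldehyde derived from 23 | CC(C)c1c2c3[C@H](C(=O)[C@@H]4C(C)(C)CCC[C@]4(C)c3c(OCc3ccccc3)c1OCc1ccccc1)[C@@H](O[Si](C)(C)C(C)(C)C)[C@]2(C=O)CC#CC(C)C | intermediate
25 | C4'α-vinyl, C4'β-(4-methylpent-2-yn-1-yl) 1,5-enyne | CC(C)c1c2c3[C@H](C(=O)[C@@H]4C(C)(C)CCC[C@]4(C)c3c(OCc3ccccc3)c1OCc1ccccc1)[C@@H](O[Si](C)(C)C(C)(C)C)[C@]2(C=C)CC#CC(C)C | intermediate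
26 | spiro 1'-isopropylbicyclo[3.1.0]hex-2'-ene (C6' syn to C14, C5' α) on the protected tetracycle | CC(C)c1c2c3[C@H](C(=O)[C@@H]4C(C)(C)CCC[C@]4(C)c3c(OCc3ccccc3)c1OCc1ccccc1)[C@@H](O[Si](C)(C)C(C)(C)C)[C@]21C=C[C@]2(C(C)C)C[C@@H]21 | intermediate
27 | 2',3'-dihydro derivative of 26 (saturated spiro thujane) | CC(C)c1c2c3[C@H](C(=O)[C@@H]4C(C)(C)CCC[C@]4(C)c3c(OCc3ccccc3)c1OCc1ccccc1)[C@@H](O[Si](C)(C)C(C)(C)C)[C@]21CC[C@]2(C(C)C)C[C@@H]21 | intermediate
28 | 11,12-catechol from 27 | CC(C)c1c2c3[C@H](C(=O)[C@@H]4C(C)(C)CCC[C@]4(C)c3c(O)c1O)[C@@H](O[Si](C)(C)C(C)(C)C)[C@]21CC[C@]2(C(C)C)C[C@@H]21 | intermediate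
29 | 11,12-ortho-quinone from 28 | CC(C)C1=C2C3[C@H](C(=O)[C@@H]4C(C)(C)CCC[C@]4(C)C=3C(=O)C1=O)[C@@H](O[Si](C)(C)C(C)(C)C)[C@]21CC[C@]2(C(C)C)C[C@@H]21 | intermediate
30 | O-10' tert-butyldimethylsilyl ether of the target | CC(C)C1=C2C3=C(C(=O)[C@@H]4C(C)(C)CCC[C@]4(C)C3=C(O)C1=O)[C@@H](O[Si](C)(C)C(C)(C)C)[C@]21CC[C@]2(C(C)C)C[C@@H]21 | intermediate
31 | target: (5R,10S)-11-hydroxyabieta-7,9(11),13-triene-6,12-dione bridged C7–C10'(S, α-OH)–C4'(S, spiro)–C14, with the (1'R,5'S)-1'-isopropylbicyclo[3.1.0]hexane spiro at C4' | CC(C)C1=C2C3=C(C(=O)[C@@H]4C(C)(C)CCC[C@]4(C)C3=C(O)C1=O)[C@@H](O)[C@]21CC[C@]2(C(C)C)C[C@@H]21 | target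

**Step count and risks**

Total steps: 22. Longest linear sequence: 18 (steps 1–9, then 14–22); steps 10–13 make the epoxy aldehyde in a side branch.

The three steps most likely to fail:

Step 16 (epoxide–arene closure). The tertiary oxirane may ionise and undergo a 1,2-shift (semipinacol or Meinwald pathway), or be captured by the C6 carbonyl oxygen, before C14 attacks; arylation would then be slow or the inversion at C4' not clean. Fallback, from 22 back to 24: N-bromosuccinimide in MeCN at 0 °C brominates C14, the only unsubstituted arene position, to give the aryl bromide F1. A bulky aluminium Lewis acid, MeAl(OAr)2 (Ar = 4-bromo-2,6-di-tert-butylphenyl), then deliberately drives the Meinwald rearrangement of the 2,2-disubstituted oxirane to the α-branched aldehyde F2 (both C4' epimers usable). An intramolecular palladium-catalysed enolate α-arylation (Pd(OAc)2, chiral phosphino-oxazoline ligand, Cs2CO3, t-BuOH, 80 °C) closes the C14–C4' bond and gives the quaternary aldehyde 24, with C4' now set by the ligand and the neighbouring silyloxy group; steps 16 and 17 are skipped.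

Step 14 (aldol). Poor facial discrimination at the formyl group, or retro-aldol of the lithium aldolate on warming, would erode C10'.

Step 6 (polyene cyclisation). Chelation of the vicinal bis-ether to the antimony complex may lower the enantioselectivity or stop the cascade at monocyclic products. Fallback, from 8 back to 9: an iodonium-initiated enantioselective polyene cyclisation (N-iodosuccinimide with a stoichiometric chiral binaphthyl phosphoramidite as nucleophilic promoter, toluene, −40 °C, then ClSO3H to complete ring closure) gives the 3β-iodo tricycle F3, and radical deiodination (Bu3SnH, AIBN, toluene, 80 °C) returns 9.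

**Further compounds**

F1 | step 16 | 14-bromo derivative of 22 | CC(C)c1c(Br)c2[C@H](C(=O)[C@@H]3C(C)(C)CCC[C@]3(C)c2c(OCc2ccccc2)c1OCc1ccccc1)[C@@H](O[Si](C)(C)C(C)(C)C)[C@]1(CC#CC(C)C)CO1
F2 | step 16 | 14-bromo α-branched aldehyde from Meinwald rearrangement of F1 (C4' epimers) | CC(C)c1c(Br)c2[C@H](C(=O)[C@@H]3C(C)(C)CCC[C@]3(C)c2c(OCc2ccccc2)c1OCc1ccccc1)[C@@H](O[Si](C)(C)C(C)(C)C)C(C=O)CC#CC(C)C
F3 | step 6 | 3β-iodo derivative of 9 (trans-fused, 5α-H, 10β-CH3) | CC(C)c1cc2CC[C@H]3C(C)(C)[C@@H](I)CC[C@]3(C)c2c(OCc2ccccc2)c1OCc1ccccc1
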